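**Retrosynthetic overview**
- The strategy rests on the quinone ring itself. With the ring numbered C1(=O), C2(OH), C3(CH3), C4(=O), C5(OH), C6(side chain), it is the bis-enol of a 3-methyl-6-alkylcyclohexane-1,2,4,5-tetraone. That tetraone is two R–CH2–CO–CO three-carbon units (C6–C1–C2 and C3–C4–C5) joined head to tail, already at the quinone oxidation level.
- Cutting C2–C3 and C5–C6 gives two 2-oxo esters: ethyl (Z)-2-oxooctadec-13-enoate and ethyl 2-oxobutanoate. A base-mediated double Claisen condensation joins them, and the only ring is closed in the last step.
- The long-chain 2-oxo ester comes from (Z)-hexadec-11-en-1-ol by way of the bromide, the Grignard reagent and diethyl oxalate. C1 of the alcohol becomes ring carbon C6, and the rest of its chain is the (Z)-pentadec-10-enyl group.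

Key step: step 3

Remark: the target has no stereocentre. Its only stereochemical element is the (Z)-C10′=C11′ alkene, which is bought with (Z)-hexadec-11-en-1-ol (a commercial pheromone component) and is never exposed to isomerising conditions.

**Step 1**
Reactants: 1 (Z)-hexadec-11-en-1-ol
Product: 2 (Z)-1-bromohexadec-11-ene [(Z)-16-bromohexadec-5-ene]
Conditions: CBr4, PPh3, CH2Cl2, 0 °C → rt
Reagents that add atoms: carbon tetrabromide, BrC(Br)(Br)Br
Why: Appel reaction: the alkoxyphosphonium ion formed from the primary alcohol is displaced by bromide in an SN2 step under neutral conditions, so the remote (Z)-alkene is neither isomerised nor brominated.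

**Step 2**
Reactants: 2 (Z)-1-bromohexadec-11-ene; 3 diethyl oxalate (3 equiv)
Product: 6 ethyl (Z)-2-oxooctadec-13-enoate, via Grignard reagent 4 (not isolated), via tetrahedral magnesium adduct 5 (not isolated)
Conditions: Mg, cat. I2, THF, 45 °C; solution added to (CO2Et)2, THF, −78 °C; 2 M HCl at −78 °C → rt
Reagents that add atoms: none
Why: Grignard formation followed by inverse addition to excess diethyl oxalate (nucleophilic acyl substitution) should stop after one addition, because the magnesium hemiketal alkoxide 5 persists at −78 °C and releases the ketone only on the acidic quench, when no organometallic is left; the isolated alkene is inert to both stages.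

**Step 3**
Reactants: 6 ethyl (Z)-2-oxooctadec-13-enoate; 7 ethyl 2-oxobutanoate (4 equiv)
Product: 11 2,5-dihydroxy-3-methyl-6-[(Z)-pentadec-10-enyl]-1,4-benzoquinone, via triketo ester 8 (not isolated), via triketo ester 9 (not isolated), via disodium quinone salt 10 (not isolated)
Conditions: 6 + 7 (premixed) added to NaOEt (alcohol-free, 5.5 equiv), toluene–THF, 0 °C → 50 °C, Ar; then cold 2 M HCl; chromatography on oxalic acid-treated silica
Reagents that add atoms: none
Why: Ethoxide deprotonates the C3 methylene of either keto ester and the enolate attacks the ester carbonyl of the other (crossed Claisen) to give triketo ester 8 or 9; the remaining CH2 next to the terminal ketone is then deprotonated and attacks the remaining ester carbonyl in a 6-(enolendo)-exo-trig Dieckmann-type acylation, so that C2–C3 and C5–C6 of the ring are both formed. The resulting 3-methyl-6-alkylcyclohexane-1,2,4,5-tetraone needs no oxidation and is deprotonated twice to the bis(vinylogous carboxylate) 10, whose stability and low solubility in the aprotic medium should pull the reversible acylations forward; acid then liberates 11. The closest known reaction is the sodium- or alkoxide-mediated self-condensation of 2-oxoalkanoate esters to 3,6-dialkyl-2,5-dihydroxy-1,4-benzoquinones, run here with two different esters. No stereocentre is created, and the (Z)-alkene, far from any acidic position, is not touched by ethoxide. The only selectivity needed is crossed over homo pairing: the fourfold excess of the cheap ester 7, fed premixed with 6 so that their ratio stays constant, should channel most of 6 into the mixed ring, and regiochemistry is no issue because 8 and 9 close to the same tetraone. The two symmetrical quinones expected as by-products (dimethyl, very polar and poorly soluble; bis-pentadecenyl, much less polar) are to be removed by trituration and chromatography.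

**Compound list**
1 | (Z)-hexadec-11-en-1-ol | CCCC/C=C\CCCCCCCCCCO | starting material
2 | (Z)-1-bromohexadec-11-ene [(Z)-16-bromohexadec-5-ene] | CCCC/C=C\CCCCCCCCCCBr | intermediate
3 | diethyl oxalate | CCOC(=O)C(=O)OCC | starting material
4 | (Z)-hexadec-11-enylmagnesium bromide | CCCC/C=C\CCCCCCCCCC[Mg]Br | intermediate
5 | bromomagnesium alkoxide of ethyl (Z)-2-ethoxy-2-hydroxyoctadec-13-enoate (tetrahedral adduct, racemic) | CCCC/C=C\CCCCCCCCCCC(O[Mg]Br)(OCC)C(=O)OCC | intermediate
6 | ethyl (Z)-2-oxooctadec-13-enoate | CCCC/C=C\CCCCCCCCCCC(=O)C(=O)OCC | intermediate
7 | ethyl 2-oxobutanoate | CCC(=O)C(=O)OCC | starting material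
8 | ethyl (Z)-3-methyl-2,4,5-trioxohenicos-16-enoate (racemic, present as its sodium enolate) | CCCC/C=C\CCCCCCCCCCC(=O)C(=O)C(C)C(=O)C(=O)OCC | intermediate
9 | ethyl 2,4,5-trioxo-3-[(Z)-pentadec-10-enyl]heptanoate (racemic, present as its sodium enolate) | CCC(=O)C(=O)C(CCCCCCCCC/C=C\CCCC)C(=O)C(=O)OCC | intermediate
10 | disodium 3-methyl-6-[(Z)-pentadec-10-enyl]-1,4-benzoquinone-2,5-diolate | CCCC/C=C\CCCCCCCCCC1=C([O-])C(=O)C(C)=C([O-])C1=O.[Na+].[Na+] | intermediate
11 | 2,5-dihydroxy-3-methyl-6-[(Z)-pentadec-10-enyl]-1,4-benzoquinone | CCCC/C=C\CCCCCCCCCC1=C(O)C(=O)C(C)=C(O)C1=O | target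

**Step count**
Total steps: 3. Longest linear sequence: 3 steps (1 → 2 → 6 → 11).

**Steps most likely to fail**

Step 3 (key condensation). Homo-pairing of each ester may compete with the crossed pairing. More seriously, aldol addition of an enolate to a ketone carbonyl, followed by lactonisation of the adduct onto the neighbouring ester, may drain both keto esters before the double acylation closes the ring. Separation of three dihydroxyquinones may also cost material. The fallback is a directed, non-statistical variant in which both ester carbonyls sit on one partner and both methylenes on the other. It sets out from Grignard reagent 4. Inverse addition of 4 to N,N′-dimethoxy-N,N′-dimethyloxamide (THF, −78 → 0 °C) should give the chelated tetrahedral mono-adduct magnesium alkoxide F1. Ethylmagnesium bromide, added to the same flask, should then attack the remaining N-methoxy-N-methylamide carbonyl to give the bis-adduct magnesium alkoxide F2. Acidic work-up releases (Z)-icos-15-ene-3,4-dione F3. Claisen acylation of either α-methylene of F3 with diethyl oxalate 3 (alcohol-free NaOEt, toluene–THF) leads to triketo ester 8 or 9, where the fallback rejoins the route. Closure to 10 and acidification to 11 follow in the same flask, and no symmetrical quinone can arise.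

Step 2 (Grignard acylation). The Grignard reagent may add a second time to the keto group if the tetrahedral adduct collapses before the quench, and Wurtz-type homocoupling may occur during magnesium insertion. The fallback is an umpolung route without an organometallic. It sets out from bromide 2. Alkylation of the sodium salt of ethyl 1,3-dithiane-2-carboxylate with 2 (NaH, DMF–toluene, 0 °C → rt) should give ethyl 2-[(Z)-hexadec-11-enyl]-1,3-dithiane-2-carboxylate F4. Alkylative hydrolysis of the dithioketal (MeI, CaCO3, aqueous MeCN, 50 °C), chosen because it leaves the alkene alone, returns to keto ester 6.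

Step 1 (bromination). Conversion of the alcohol may be incomplete, or phosphine oxide and bromoform may be carried over; either would quench or stall the magnesium insertion of step 2. The fallback avoids both the halide and the Grignard reagent. It sets out from alcohol 1. Dess–Martin oxidation (CH2Cl2, rt) should give (Z)-hexadec-11-enal F5. Horner–Wadsworth–Emmons olefination with ethyl 2-[(tert-butyldimethylsilyl)oxy]-2-(diethoxyphosphoryl)acetate (LiHMDS, THF, −78 °C → rt) should give ethyl (13Z)-2-[(tert-butyldimethylsilyl)oxy]octadeca-2,13-dienoate F6; either geometry of the enol ether serves. Fluoride desilylation (Et3N·3HF, THF) unmasks the 2-oxo group and returns to keto ester 6, bypassing 2, 4 and 5.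

**Further compounds**
F1 | step 3 | bromomagnesium alkoxide of (Z)-2-hydroxy-N-methoxy-2-[methoxy(methyl)amino]-N-methyloctadec-13-enamide (tetrahedral mono-adduct) | CCCC/C=C\CCCCCCCCCCC(O[Mg]Br)(N(C)OC)C(=O)N(C)OC
F2 | step 3 | bis(bromomagnesium) dialkoxide of (Z)-3,4-bis[methoxy(methyl)amino]icos-15-ene-3,4-diol (bis-adduct) | CCCC/C=C\CCCCCCCCCCC(O[Mg]Br)(N(C)OC)C(CC)(O[Mg]Br)N(C)OC
F3 | step 3 | (Z)-icos-15-ene-3,4-dione | CCCC/C=C\CCCCCCCCCCC(=O)C(=O)CC
F4 | step 2 | ethyl 2-[(Z)-hexadec-11-enyl]-1,3-dithiane-2-carboxylate | CCCC/C=C\CCCCCCCCCCC1(C(=O)OCC)SCCCS1
F5 | step 1 | (Z)-hexadec-11-enal | CCCC/C=C\CCCCCCCCCC=O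
F6 | step 1 | ethyl (13Z)-2-[(tert-butyldimethylsilyl)oxy]octadeca-2,13-dienoate | CCCC/C=C\CCCCCCCCCC=C(O[Si](C)(C)C(C)(C)C)C(=O)OCC
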